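Read the substrate column first: it gives a clock, and the clock gives a ceiling for the target.

| flask | substrate | partner | temperature | remark | time |
|---|---|---|---|---|---|
| ash | 6 mM | 2 equiv | 24 °C | run made earlier |  |
| oak | 9 mM | 2 equiv | 32 °C | run made earlier |  |
| Thursday's | 12 mM | 2.00 equiv | 20 °C |  | 50 min |
| Tuesday's | 12 mM | 2.00 equiv | 35 °C |  | 50 min |
| Friday's | 12 mM | 2.00 equiv |  | at 20 °C until 25 min, from then on at 35 °C | 50 min |

| run | time / min | target / % | substrate / % |
|---|---|---|---|
| ash | 1.50 | 0 | 95.3 |
| ash | 5.00 | 0.7 | 84.7 |
| ash | 8.00 | 0.8 | 75.4 |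
| ash | 12.0 | 1.5 | 66.0 |
| ash | 20.0 | 4.9 | 50.7 |
| ash | 25.0 | 8.1 | 44.7 |
| ash | 30.0 | 10.7 | 38.2 |
| oak | 0.833 | 0 | 92.3 |
| oak | 3.00 | 1.2 | 75.6 |
| oak | 4.00 | 0.9 | 68.8 |
| oak | 6.00 | 2.7 | 56.6 |
| oak | 12.0 | 12.1 | 34.2 |
| oak | 15.0 | 16.9 | 26.5 |

(each reading ± 0.5 percentage points)

- the flask with the highest amount of target, in percent of the substrate charged ("all alike" if they lie within 1.5 percentage points) (Thursday's / Tuesday's / Friday's / all alike)
- final target, as a percentage of the substrate charged, in Thursday's
- final target, as a percentage of the substrate charged, in Tuesday's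
- final target, as a percentage of the substrate charged, in Friday's

In the ash and oak runs c(substrate) falls by a steady fraction per minute, a first-order fall with no concentration in its constant: 0.0321 /min at 24 °C and 0.0885 /min at 32 °C. Stretching that ratio steadily over the degrees, I get 0.0193 /min at 20 °C and 0.130 /min at 35 °C.

The zero of my scale is a flask without lag, where whatever leaves the substrate is target at once. In Thursday's, 38.1 % of the substrate stays at 50 min, so the part gone, 61.9 %, is the ceiling, the most target that flask can hold if target comes through what has left the substrate.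

Now the rungs, fastest first. Tuesday's substrate life is 7.72 min, far shorter than the time, so if the fall runs one way to the end, I estimate its ceiling at 99.8 %. Thursday's life is 51.8 min, about the time itself. Slower comes the hand-over to target: the pool divided by the target's late rate of gain gives 88.1 min in the ash run and 35.9 min in the oak run, 2.83 and 3.18 substrate lives. The ash run's last reading stands at the same clock reading as Thursday's end, with 17.3 % of the part gone as target. If the charge does not count, Thursday's gets 10.7 %. I put Tuesday's highest and Friday's between.

The forecast says Tuesday's, with 11 % for Thursday's, 77 % for Tuesday's and 54 % for Friday's; of the substrate's fall it writes “the partner seems not to matter in this step”.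

The flask gives Tuesday's: 21.6 % in Thursday's, 63.7 % in Tuesday's, 52.0 % in Friday's.

    substrate ⇌ open intermediate (K = 22.0, k = 0.0200 /min, Ea = 98.0 kJ/mol, ΔH = −45.0 kJ/mol)
    partner → second intermediate (k = 0.0220 /min, Ea = 88.0 kJ/mol)
    open intermediate + second intermediate → target (k = 2.90 /M/min, Ea = 50.0 kJ/mol)
    second intermediate → side product (k = 0.0120 /min, Ea = 93.0 kJ/mol)
    partner ⇌ dormant form (K = 1.10, k = 0.0480 /min, Ea = 87.0 kJ/mol, ΔH = −2.00 kJ/mol)
    (constants at 20 °C)

Thursday's keeps 37.7 % substrate against my 38.1 %, and its open intermediate, the resting state there, holds 40.7 %, more than the substrate. Its target is a third of the ceiling, twice the ash share, on twice the ash charge.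

Take Thursday's with 20 mM of substrate: the clock has no concentration in it, so the ceiling stays 61.9 %. Computed, that flask keeps 37.6 % substrate and reaches 29.1 % target, 47.0 % of the ceiling.

The readings are simulated on assumed constants; the scatter is artificial.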